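The route rests on cutting ring A at C3–C4 and C5–C10, which opens both rings of the eudesmane to an acyclic 1,7,9-decatriene. The feature used is the contiguous triad C4 (quaternary, CH3 and O), C5 (H) and C10 (quaternary, CH3) in ring A. C4=C5 becomes an (E)-2-methylenal, and C10 becomes the tethered end of the diene C10=C1–C2=C3. One enantioselective type 1 intramolecular Diels–Alder reaction closes rings A and B and sets all three centres. The 4α-formyl carbon is later exchanged for oxygen with retention. The precursor is a 2,8-dimethylundeca-2,8,10-trienal whose C8 carbonyl stays masked as the 1,3-dithiane from the linchpin assembly, inert to Lewis acid.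

Key step: step 8

Remarks
- Eudesmane numbering is used for all intermediates, including the acyclic ones. The target reads as 3β-O-angelate (equatorial, Z ester alkene), 4α-OAc/4β-CH3, 5α-H and 10β-CH3 on a trans-decalin, with C7=C11 isopropylidene and a C8 ketone.
- The carbinol carbon in 16 and 17 and C7 in 27 and 28 are erased later. They are left undefined.
- Assumption: the (S)-configured catalyst is written in step 8, on the basis of the formyl C–H···O binding model for 2-substituted enals. If the first run shows the opposite sense of induction, the equally available (R)-catalyst is used and nothing else changes.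

Step 1
Reactants: 1 acrolein; 2 ethyl 2-(triphenylphosphoranylidene)propanoate
Product: 3 ethyl (2E)-2-methylpenta-2,4-dienoate
Conditions: CH2Cl2, 0 °C to rt
Reagents that add atoms: none
Why: Wittig olefination with a stabilised α-methyl ylide is (E)-selective, so the vinyl group ends up cis to the methyl group and trans to the ester carbon (the future C9), which is the diene geometry that step 8 needs.

Step 2
Reactants: 3 ethyl (2E)-2-methylpenta-2,4-dienoate
Product: 4 (2E)-2-methylpenta-2,4-dien-1-ol
Conditions: DIBAL-H, CH2Cl2, −78 °C
Reagents that add atoms: none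
Why: DIBAL-H reduction of a conjugated ester at low temperature proceeds by 1,2-hydride delivery to the allylic alcohol and leaves the diene and its geometry untouched.

Step 3
Reactants: 4 (2E)-2-methylpenta-2,4-dien-1-ol
Product: 5 (3E)-5-bromo-4-methylpenta-1,3-diene
Conditions: PBr3, Et2O, −10 to 0 °C, used crude
Reagents that add atoms: phosphorus tribromide, BrP(Br)Br
Why: Bromination of a primary allylic alcohol through its phosphite ester is an SN2 displacement that keeps the (E)-geometry when run cold, and the labile bromide is used without purification.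

Step 4
Reactants: 6 1,3-dithiane; 7 2-(2-bromoethyl)-1,3-dioxolane
Product: 9 2-[2-(1,3-dioxolan-2-yl)ethyl]-1,3-dithiane, via 2-lithio-1,3-dithiane 8 (not isolated)
Conditions: n-BuLi, THF, −30 °C; then 7, −78 °C to rt
Reagents that add atoms: none
Why: Corey–Seebach umpolung: the dithiane carbanion (the future C8) displaces the unhindered primary bromide in an SN2 reaction, and the less reactive of the two electrophiles is deliberately used in the easier first alkylation.

Step 5
Reactants: 9 2-[2-(1,3-dioxolan-2-yl)ethyl]-1,3-dithiane; 5 (3E)-5-bromo-4-methylpenta-1,3-diene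
Product: 11 2-[2-(1,3-dioxolan-2-yl)ethyl]-2-[(2E)-2-methylpenta-2,4-dien-1-yl]-1,3-dithiane, via lithiated dithiane 10 (not isolated)
Conditions: n-BuLi, THF, −25 °C; then 5, −78 to 0 °C
Reagents that add atoms: none
Why: A second Corey–Seebach alkylation, in which the hindered tertiary carbanion meets a highly reactive primary allylic bromide and attacks its CH2 terminus (SN2), forms C8–C9 without touching the diene geometry.

Step 6
Reactants: 11 2-[2-(1,3-dioxolan-2-yl)ethyl]-2-[(2E)-2-methylpenta-2,4-dien-1-yl]-1,3-dithiane
Product: 12 3-{2-[(2E)-2-methylpenta-2,4-dien-1-yl]-1,3-dithian-2-yl}propanal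
Conditions: 2 M HCl, THF, rt
Reagents that add atoms: water, O
Why: Acid-catalysed acetal hydrolysis is chemoselective because the S,S-acetal is inert to dilute aqueous acid, which avoids having to tell an aldehyde O,O-acetal from a ketone O,O-ketal and never exposes the isomerisation-prone β,γ-unsaturated ketone.

Step 7
Reactants: 12 3-{2-[(2E)-2-methylpenta-2,4-dien-1-yl]-1,3-dithian-2-yl}propanal; 13 2-(triphenylphosphoranylidene)propanal
Product: 14 (2E,8E)-2,8-dimethyl-6,6-(propane-1,3-diyldisulfanediyl)undeca-2,8,10-trienal (C8 as spiro-1,3-dithiane)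
Conditions: toluene, 80 °C
Reagents that add atoms: none
Why: Wittig olefination with the stabilised formyl ylide gives the (E)-2-methylenal directly at the aldehyde oxidation level, placing the C4 methyl cis to C6, and the temperature stays well below what an uncatalysed cycloaddition of this hindered diene would need.

Step 8
Reactants: 14 (2E,8E)-2,8-dimethyl-6,6-(propane-1,3-diyldisulfanediyl)undeca-2,8,10-trienal
Product: 15 trans-fused Δ1-octalin adduct: 4α-CHO, 4β-CH3, 5α-H, 10β-CH3, C8 spiro-1,3-dithiane
Conditions: (S)-oxazaborolidine [from (S)-α,α-diphenylprolinol and o-tolylboroxine]·Tf2NH (20 mol %), CH2Cl2, −40 to 0 °C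
Reagents that add atoms: none
Why: The boron-bound formyl group lowers the LUMO of the C4=C5 enal and the diene C10=C1–C2=C3 adds to it suprafacially in a concerted, asynchronous [4+2] process, a catalytic enantioselective type 1 intramolecular Diels–Alder reaction of a 1,7,9-decatriene as known for 2-methyl-2-enals with cationic oxazaborolidines and acyloxyboranes. Ring A closes as the new cyclohexene through both new bonds (C3–C4 and C5–C10), and ring B closes as the six-membered tether ring (C5–C6–C7–C8–C9–C10) through C5–C10 alone, in the fused mode that a tether on the diene terminus dictates, so regiochemistry is not in question. C4 follows from the (E)-geometry of the enal, which keeps the C4 methyl cis to C6 and the formyl group cis to H5. C5 and C10 follow from the topology with formyl endo and a chair-like tether exo on a diene whose C9 is outside and whose methyl is inside, which places H5 and CHO on the face opposite the C10 methyl (trans fusion, 4α-CHO, 4β- and 10β-CH3). The absolute sense comes from the catalyst, whose aryl group covers one face of the s-trans enal held by B–O coordination and a formyl C–H···O contact, so that the diene reaches the Re face of C4. The selectivities needed are endo over exo and one enal face over the other; the first is secured by the (E,E)-triene geometry and Lewis-acid-enhanced secondary overlap, and the dithiane helps by folding the chain (Thorpe–Ingold effect) without ionising or isomerising the skipped diene as an O,O-ketal next to C9 could.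

Step 9
Reactants: 15 trans-fused Δ1-octalin adduct
Product: 16 4α-(1-hydroxyethyl) carbinol of 15 (epimers at the carbinol carbon), C8 spiro-1,3-dithiane
Conditions: MeMgBr, Et2O/THF, −20 to 0 °C
Reagents that add atoms: methylmagnesium bromide, C[Mg]Br
Why: Grignard addition to a non-enolisable aldehyde is straightforward; the new carbinol centre is left uncontrolled because step 11 erases it, and the added methyl turns the oxidation-sensitive formyl group into the precursor of an acetyl group whose only good migrating group is C4.

Step 10
Reactants: 16 4α-(1-hydroxyethyl) carbinol, C8 dithiane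
Product: 17 4α-(1-hydroxyethyl) carbinol, C8 as 1,3-dioxolane
Conditions: PhI(OCOCF3)2, HOCH2CH2OH, MeCN, 0 °C to rt
Reagents that add atoms: ethylene glycol, OCCO
Why: Oxidative transketalisation (iodine(III) activates sulfur, the thionium ion is captured by the diol) replaces the mask that would not survive Cr(VI), Pd/H2 or peracid by a dioxolane in one operation, and it is safe here because C10 is now quaternary and no alkene can move into conjugation with C8.

Step 11
Reactants: 17 4α-(1-hydroxyethyl) carbinol, C8 dioxolane
Product: 19 4α-acetyl-4β,10β-dimethyl-5α-H-Δ1-octalin-3,8-dione 8-ethylene ketal, via methyl ketone 18 (not isolated)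
Conditions: CrO3, 3,5-dimethylpyrazole (excess), CH2Cl2, −20 to 0 °C
Reagents that add atoms: chromium trioxide, O=[Cr](=O)=O
Why: The Cr(VI)–pyrazole reagent first oxidises the secondary alcohol and then performs an allylic oxidation at C3, the only allylic carbon that carries hydrogen (C10 is quaternary), to give the Δ1-3-ketone without touching the ketal or the quaternary centres.

Step 12
Reactants: 19 ene-dione ketal
Product: 20 4α-acetyl-4β,10β-dimethyl-5α-H-trans-decalin-3,8-dione 8-ethylene ketal
Conditions: H2 (1 atm), Pd/C, EtOAc, rt
Reagents that add atoms: none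
Why: Heterogeneous catalytic hydrogenation saturates the disubstituted enone C1=C2 bond selectively over both ketones and creates no stereocentre.

Step 13
Reactants: 20 saturated dione ketal
Product: 21 3β-hydroxy-4α-acetyl-4β,10β-dimethyl-5α-H-trans-decal-8-one ethylene ketal
Conditions: NaBH4 (limiting), MeOH/CH2Cl2, −40 to −10 °C
Reagents that add atoms: none
Why: Borohydride reduction is chemoselective for the ring ketone over the acyclic tert-alkyl methyl ketone and stereoselective because hydride arrives along the axial α-trajectory, the β-face being screened by the axial methyls on C4 and C10, which sets the equatorial 3β-OH.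

Step 14
Reactants: 21 3β-hydroxy-4α-acetyl ketal
Product: 22 3β-hydroxy-4α-acetoxy-4β,10β-dimethyl-5α-H-trans-decal-8-one ethylene ketal
Conditions: mCPBA, NaHCO3, CH2Cl2, rt to 40 °C
Reagents that add atoms: 3-chloroperoxybenzoic acid (mCPBA), OOC(=O)c1cccc(Cl)c1
Why: Baeyer–Villiger oxidation: in the Criegee intermediate the tertiary C4 migrates far better than methyl and does so with retention, so the α-C–C bond made in step 8 becomes the 4α-C–O bond, while the ketal shields C8 from the peracid.

Step 15
Reactants: 22 3β-hydroxy-4α-acetoxy ketal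
Product: 24 3β,4α-dihydroxy-4β,10β-dimethyl-5α-H-trans-decal-8-one, via diol ketal 23 (not isolated)
Conditions: K2CO3 (cat.), MeOH, rt; then 2 M HCl to pH 1, rt
Reagents that add atoms: water, O
Why: Base-catalysed transesterification followed by acid-catalysed ketal hydrolysis in the same flask frees the diol and the C8 ketone; the acetyl group is given up on purpose because, next to a free 3-OH, it would shift to O3 during any later acylation.

Step 16
Reactants: 24 keto diol
Product: 25 3β,4α-bis(trimethylsilyloxy)-4β,10β-dimethyl-5α-H-trans-decal-8-one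
Conditions: TMSOTf, 2,6-lutidine, CH2Cl2, −78 to −20 °C
Reagents that add atoms: trimethylsilyl trifluoromethanesulfonate, C[Si](C)(C)OS(=O)(=O)C(F)(F)F
Why: Silyl triflate with a hindered pyridine base silylates both the secondary and the tertiary hydroxyl (silyl ether protection), so that the next two steps see a single acidic site and a single free alcohol.

Step 17
Reactants: 25 bis-TMS ketone
Product: 27 7-(2-hydroxypropan-2-yl) aldol of 25 (C7 undefined), via lithium enolate 26 (not isolated)
Conditions: LDA, THF, −78 °C; ZnCl2; acetone, −78 to −30 °C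
Reagents that add atoms: acetone, CC(C)=O
Why: Directed aldol addition: kinetic deprotonation occurs at C7 since C9 is neopentyl and a Δ7 enolate is also the less strained one in this trans-decalone, zinc chelation holds the otherwise reversible adduct with acetone, and the new C7 centre is irrelevant because step 18 removes it.

Step 18
Reactants: 27 aldol
Product: 30 3β,4α-dihydroxyeudesm-7(11)-en-8-one, via tertiary mesylate 28 (not isolated), via bis-TMS enone 29 (not isolated)
Conditions: MsCl, Et3N, CH2Cl2, 0 °C to rt; DBU; then 1 M HCl, THF, rt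
Reagents that add atoms: none
Why: Sulfene-type mesylation of the only free (tertiary) alcohol and base-induced E1cB elimination through the C7 enolate give the conjugated tetrasubstituted isopropylidene ketone (DBU also conjugates any isopropenyl isomer), and dilute acid then cleaves both trimethylsilyl ethers.

Step 19
Reactants: 30 3β,4α-dihydroxyeudesm-7(11)-en-8-one; 31 angelic acid [(2Z)-2-methylbut-2-enoic acid]
Product: 33 3β-angeloyloxy-4α-hydroxyeudesm-7(11)-en-8-one, via mixed anhydride 32 (not isolated)
Conditions: 31, 2,4,6-Cl3C6H2COCl, Et3N, toluene, rt; then 30, 80 °C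
Reagents that add atoms: none
Why: Yamaguchi-type mixed-anhydride esterification run without nucleophilic catalyst is the established way to transfer the angeloyl group with its (Z)-geometry intact, and only the secondary equatorial 3β-OH reacts because the tertiary 4α-OH is far more hindered.

Step 20
Reactants: 33 3β-angeloyloxy-4α-hydroxyeudesm-7(11)-en-8-one
Product: 34 3β-angeloyloxy-4α-acetoxyeudesm-7(11)-en-8-one (target, CNP0141494.1)
Conditions: Ac2O, DMAP, Et3N, CH2Cl2, rt to 40 °C
Reagents that add atoms: acetic anhydride, CC(=O)OC(C)=O
Why: DMAP-catalysed acyl transfer with the small acetyl group esterifies the remaining tertiary alcohol without breaking its C–O bond, so C4 keeps its configuration, and the hindered conjugated angelate neither migrates nor isomerises under these mild basic conditions.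

Compound list
1 | acrolein | C=CC=O | starting material
2 | ethyl 2-(triphenylphosphoranylidene)propanoate | CCOC(=O)C(C)=P(c1ccccc1)(c1ccccc1)c1ccccc1 | starting material
3 | ethyl (2E)-2-methylpenta-2,4-dienoate | C=C/C=C(\C)C(=O)OCC | intermediate
4 | (2E)-2-methylpenta-2,4-dien-1-ol | C=C/C=C(\C)CO | intermediate
5 | (3E)-5-bromo-4-methylpenta-1,3-diene | C=C/C=C(\C)CBr | intermediate
6 | 1,3-dithiane | C1CSCSC1 | starting material
7 | 2-(2-bromoethyl)-1,3-dioxolane | BrCCC1OCCO1 | starting material
8 | 2-lithio-1,3-dithiane | [Li]C1SCCCS1 | intermediate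
9 | 2-[2-(1,3-dioxolan-2-yl)ethyl]-1,3-dithiane | C1CSC(CCC2OCCO2)SC1 | intermediate
10 | 2-lithio derivative of 9 | [Li]C1(CCC2OCCO2)SCCCS1 | intermediate
11 | 2-[2-(1,3-dioxolan-2-yl)ethyl]-2-[(2E)-2-methylpenta-2,4-dien-1-yl]-1,3-dithiane | C=C/C=C(\C)CC1(CCC2OCCO2)SCCCS1 | intermediate
12 | 3-{2-[(2E)-2-methylpenta-2,4-dien-1-yl]-1,3-dithian-2-yl}propanal | C=C/C=C(\C)CC1(CCC=O)SCCCS1 | intermediate
13 | 2-(triphenylphosphoranylidene)propanal | CC(C=O)=P(c1ccccc1)(c1ccccc1)c1ccccc1 | starting material
14 | (2E,8E)-2,8-dimethylundeca-2,8,10-trienal, C6 of the chain (C8) as spiro-1,3-dithiane | C=C/C=C(\C)CC1(CC/C=C(\C)C=O)SCCCS1 | intermediate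
15 | adduct: 4α-CHO, 4β-CH3, 5α-H, 10β-CH3, Δ1, C8 dithiane | O=C[C@]1(C)CC=C[C@]2(C)CC3(CC[C@H]21)SCCCS3 | intermediate
16 | 4α-(1-hydroxyethyl) carbinol, Δ1, C8 dithiane | CC(O)[C@]1(C)CC=C[C@]2(C)CC3(CC[C@H]21)SCCCS3 | intermediate
17 | 4α-(1-hydroxyethyl) carbinol, Δ1, C8 dioxolane | CC(O)[C@]1(C)CC=C[C@]2(C)CC3(CC[C@H]21)OCCO3 | intermediate
18 | 4α-acetyl, Δ1, C8 dioxolane | CC(=O)[C@]1(C)CC=C[C@]2(C)CC3(CC[C@H]21)OCCO3 | intermediate
19 | 4α-acetyl-Δ1-3-ketone, C8 dioxolane | CC(=O)[C@]1(C)C(=O)C=C[C@]2(C)CC3(CC[C@H]21)OCCO3 | intermediate
20 | 4α-acetyl-3-ketone, C8 dioxolane | CC(=O)[C@]1(C)C(=O)CC[C@]2(C)CC3(CC[C@H]21)OCCO3 | intermediate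
21 | 3β-hydroxy-4α-acetyl, C8 dioxolane | O[C@H]1CC[C@]2(C)CC3(OCCO3)CC[C@H]2[C@]1(C)C(C)=O | intermediate
22 | 3β-hydroxy-4α-acetoxy, C8 dioxolane | O[C@H]1CC[C@]2(C)CC3(OCCO3)CC[C@H]2[C@]1(C)OC(C)=O | intermediate
23 | 3β,4α-diol, C8 dioxolane | O[C@H]1CC[C@]2(C)CC3(OCCO3)CC[C@H]2[C@]1(C)O | intermediate
24 | 3β,4α-dihydroxy-4β,10β-dimethyl-5α-H-trans-decal-8-one | O[C@H]1CC[C@]2(C)CC(=O)CC[C@H]2[C@]1(C)O | intermediate
25 | bis-TMS ether of 24 | C[Si](C)(C)O[C@H]1CC[C@]2(C)CC(=O)CC[C@H]2[C@]1(C)O[Si](C)(C)C | intermediate
26 | Δ7 lithium enolate of 25 | C[Si](C)(C)O[C@H]1CC[C@]2(C)CC(O[Li])=CC[C@H]2[C@]1(C)O[Si](C)(C)C | intermediate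
27 | 7-(2-hydroxypropan-2-yl) aldol of 25 | C[Si](C)(C)O[C@H]1CC[C@]2(C)CC(=O)C(C(C)(C)O)C[C@H]2[C@]1(C)O[Si](C)(C)C | intermediate
28 | tertiary mesylate of 27 | C[Si](C)(C)O[C@H]1CC[C@]2(C)CC(=O)C(C(C)(C)OS(C)(=O)=O)C[C@H]2[C@]1(C)O[Si](C)(C)C | intermediate
29 | 3β,4α-bis(trimethylsilyloxy)eudesm-7(11)-en-8-one | C[Si](C)(C)O[C@H]1CC[C@]2(C)CC(=O)C(=C(C)C)C[C@H]2[C@]1(C)O[Si](C)(C)C | intermediate
30 | 3β,4α-dihydroxyeudesm-7(11)-en-8-one | O[C@H]1CC[C@]2(C)CC(=O)C(=C(C)C)C[C@H]2[C@]1(C)O | intermediate
31 | angelic acid | C/C=C(/C)C(=O)O | starting material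
32 | angelic 2,4,6-trichlorobenzoic anhydride | C/C=C(/C)C(=O)OC(=O)c1c(Cl)cc(Cl)cc1Cl | intermediate
33 | 3β-angeloyloxy-4α-hydroxyeudesm-7(11)-en-8-one | C/C=C(/C)C(=O)O[C@H]1CC[C@]2(C)CC(=O)C(=C(C)C)C[C@H]2[C@]1(C)O | intermediate
34 | 3β-angeloyloxy-4α-acetoxyeudesm-7(11)-en-8-one | C/C=C(/C)C(=O)O[C@H]1CC[C@]2(C)CC(=O)C(=C(C)C)C[C@H]2[C@]1(C)OC(C)=O | target

Total step count: 20. Longest linear sequence: 19 (steps 1–3 and 5–20; step 4 is the side branch).

Steps most likely to fail

1. Step 8.
- What may go wrong: The inside methyl on C10 raises the energy of the s-cis diene. It also crowds the forming C5–C10 bond, where two quaternary carbons with 1,3-related methyls arise together. Turnover may therefore be too slow at temperatures where catalyst control still holds. Sulfur may compete for boron. An exo-formyl (cis-fused) mode or an uncatalysed background reaction may erode diastereo- and enantioselectivity.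
- Fallback: It sets out from 14 and comes back at 15, and it keeps the same two bonds. Compound 14 is condensed with (2R,3R)-butane-2,3-diol (PPTS, benzene, removal of water) to give the (4R,5R)-4,5-dimethyl-1,3-dioxolane acetal of the trienal F1. Catalytic TMSOTf in CH2Cl2 at −78 °C opens this acetal to a vinyl-oxocarbenium ion, which is a far stronger dienophile than a Lewis-acid-bound enal (ionic Diels–Alder reaction). This ion cyclises and recloses to the (4R,5R)-4,5-dimethyl-1,3-dioxolane acetal of the adduct F2. The C2-symmetric diol makes the two enal faces diastereotopic, so any unwanted adduct is a diastereomer that can be separated. Aqueous trifluoroacetic acid in THF, to which the dithiane is inert, then releases 15.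

2. Step 11.
- What may go wrong: Hydrogen abstraction at the neopentyl C3 may be slow. The delocalised allyl intermediate may also take up oxygen at C1 instead of C3 (allylic transposition). The large excess of oxidant may cause over-oxidation.
- Fallback: It sets out from 17 and comes back at 19. Dess–Martin oxidation gives methyl ketone 18, which is now isolated. SeO2 (cat.)/t-BuOOH in CH2Cl2 then acts by an ene reaction at C1 followed by a [2,3]-shift. This pericyclic double transposition can only return oxygen to C3, and it gives the 4α-acetyl-Δ1-3-ol ketal F3. A second Dess–Martin oxidation converts that alcohol into 19.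

3. Step 19.
- What may go wrong: Acylation of the hindered 3β-OH may be slow. That gives the activated angeloyl species time to isomerise from Z to E, so that tigloyl transfer contaminates the ester.
- Fallback: It sets out from 30 and comes back at 33. O3 is esterified (EDC, DMAP, CH2Cl2) with 2-[bis(2,2,2-trifluoroethoxy)phosphoryl]propanoic acid, a saturated acid with no alkene to isomerise, to give the 3β-phosphonopropionate of the enone diol F4. A Still–Gennari olefination (KHMDS, 18-crown-6, THF, −78 °C, acetaldehyde) then builds the (Z)-2-methylbut-2-enoate on the molecule and delivers 33.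

Further compounds
F1 | step 8 | (4R,5R)-4,5-dimethyl-1,3-dioxolane acetal of trienal 14 | C=C/C=C(\C)CC1(CC/C=C(\C)C2O[C@H](C)[C@@H](C)O2)SCCCS1
F2 | step 8 | (4R,5R)-4,5-dimethyl-1,3-dioxolane acetal of adduct 15 | C4(O[C@H](C)[C@@H](C)O4)[C@]1(C)CC=C[C@]2(C)CC3(CC[C@H]21)SCCCS3
F3 | step 11 | 4α-acetyl-3-hydroxy-4β,10β-dimethyl-5α-H-Δ1-octalin-8-one ethylene ketal (C3 erased in the next operation) | CC(=O)[C@]1(C)C(O)C=C[C@]2(C)CC3(CC[C@H]21)OCCO3
F4 | step 19 | 3β-{2-[bis(2,2,2-trifluoroethoxy)phosphoryl]propanoyloxy}-4α-hydroxyeudesm-7(11)-en-8-one | CC(C(=O)O[C@H]1CC[C@]2(C)CC(=O)C(=C(C)C)C[C@H]2[C@]1(C)O)P(=O)(OCC(F)(F)F)OCC(F)(F)F
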